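**Plan**

- Retrosynthesis: cut the C8 ester; cut the lactone at C7–C11 (with C11=C13) back to a 6-hydroxy-7,8-(E)-alkene; then cut O–C10 and C9–C10 together. This re-forms O–C7 and leads to a 2-vinyl-3,6-dihydro-2H-pyran that carries a CH2C(O)C(N2)CH3 arm on C3; the pyran comes from a furan.
- Enabling feature: the ring oxygen joins C3 and C10 of a cyclodecane, C10 is alpha to the C1 ketone (a carbenoid site), and C9–C8–C7 is an allyl unit whose end C7 can be tied to the same oxygen in a six-membered ring (O, C3–C7).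
- Forward: furan → dihydropyran (Achmatowicz) → oxolanone ring closed at O–C10 while the six-membered ring expands to the ten-membered carbocycle → dehydrogenation to the 3(2H)-furanone → methylene lactone annulated on C6–C7 → C8 ester.
- Stereochemistry: one carbinol centre (C7, from a Sharpless kinetic resolution, later destroyed) sets C3 (Kishi reduction) and C6 (Luche reduction, then Mitsunobu inversion). C3 sets C10 through the bridged bicycle. C6 sets the 7,8-epoxide (matched Sharpless epoxidation), whose opening with inversion sets C7 and keeps C8.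

Key step: step 10

Remarks: C1–C15 in the text are germacrane labels of the target (C1 ketone carbon, C3 and C10 the carbons joined by the ring oxygen, C6 the lactone O-bearing carbon, C8 the ester-bearing carbon, C11–C13 the methylene lactone carbons); compound names carry their own systematic locants. Diazoethane is used as a freshly prepared ethereal solution.

**Step 1**
Reactants: 1 furan-3-ylmethanol; 2 trimethyl orthoacetate
Product: 3 methyl 2-(3-methylfuran-2-yl)acetate
Conditions: 2 (excess), EtCO2H (cat.), 130 °C, MeOH distilled off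
Reagents that add atoms: none
Why: Johnson–Claisen rearrangement of the 3-furylmethyl ketene acetal puts the acetate carbon on furan C2, and re-aromatisation leaves the 3-methyl group; no stereocentre is formed.

**Step 2**
Reactants: 3 methyl 2-(3-methylfuran-2-yl)acetate
Product: 4 methyl 2-(5-formyl-3-methylfuran-2-yl)acetate
Conditions: POCl3, DMF, 0 °C to rt; then ice-water
Reagents that add atoms: N,N-dimethylformamide CN(C)C=O; water O
Why: Vilsmeier–Haack formylation should occur at the only free alpha position of the electron-rich 2,3-dialkylfuran.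

**Step 3**
Reactants: 4 methyl 2-(5-formyl-3-methylfuran-2-yl)acetate
Product: 5 methyl 2-[5-(1-hydroxyprop-2-en-1-yl)-3-methylfuran-2-yl]acetate (racemic)
Conditions: CH2=CHMgBr, THF, −78 °C; then aq. NH4Cl
Reagents that add atoms: vinylmagnesium bromide C=C[Mg]Br
Why: Grignard 1,2-addition to the aldehyde is much faster than attack on the methyl ester at −78 °C; the carbinol forms as a racemate.

**Step 4**
Reactants: 5 methyl 2-[5-(1-hydroxyprop-2-en-1-yl)-3-methylfuran-2-yl]acetate (racemic)
Product: 6 methyl 2-[(6R)-2-hydroxy-3-methyl-5-oxo-6-vinyl-5,6-dihydro-2H-pyran-2-yl]acetate (hemiketal, both C-2 epimers)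
Conditions: Ti(OiPr)4 (cat.), D-(−)-diisopropyl tartrate, t-BuOOH (0.5 equiv), 4 Å MS, CH2Cl2, −20 °C
Reagents that add atoms: tert-butyl hydroperoxide CC(C)(C)OO
Why: Sharpless kinetic resolution of a 2-furylcarbinol, run as an Achmatowicz rearrangement: with the D-tartrate the (R)-carbinol is the fast enantiomer and is oxidised to the pyranone while the (S)-alcohol is left, so at or below half conversion 6 should form in high ee with its carbinol centre (later C7) unchanged.

**Step 5**
Reactants: 6 methyl 2-[(6R)-2-hydroxy-3-methyl-5-oxo-6-vinyl-5,6-dihydro-2H-pyran-2-yl]acetate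
Product: 7 methyl 2-[(2S,6R)-3-methyl-5-oxo-6-vinyl-5,6-dihydro-2H-pyran-2-yl]acetate
Conditions: Et3SiH, CF3CO2H, CH2Cl2, −40 to 0 °C
Reagents that add atoms: none
Why: Kishi reduction: the hemiketal ionises to the oxocarbenium ion and axial hydride delivery gives the 2,6-cis-dihydropyranone, which sets C3 (S) with the acetate arm cis to the vinyl group.

**Step 6**
Reactants: 7 methyl 2-[(2S,6R)-3-methyl-5-oxo-6-vinyl-5,6-dihydro-2H-pyran-2-yl]acetate
Product: 8 methyl 2-[(2S,5S,6R)-5-hydroxy-3-methyl-6-vinyl-5,6-dihydro-2H-pyran-2-yl]acetate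
Conditions: NaBH4, CeCl3·7H2O, MeOH, −78 °C
Reagents that add atoms: none
Why: Luche 1,2-reduction; axial hydride attack should give the equatorial alcohol trans to the neighbouring vinyl group.

**Step 7**
Reactants: 8 methyl 2-[(2S,5S,6R)-5-hydroxy-3-methyl-6-vinyl-5,6-dihydro-2H-pyran-2-yl]acetate; 9 4-methoxyphenol
Product: 10 methyl 2-[(2S,5R,6R)-5-(4-methoxyphenoxy)-3-methyl-6-vinyl-5,6-dihydro-2H-pyran-2-yl]acetate
Conditions: PPh3, DIAD, toluene, 0 °C to rt
Reagents that add atoms: none
Why: Mitsunobu etherification inverts the allylic carbinol (SN2), so the C6 oxygen becomes cis to the acetate arm as the target requires, and protects it as an aryl ether in the same operation.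

**Step 8**
Reactants: 10 methyl 2-[(2S,5R,6R)-5-(4-methoxyphenoxy)-3-methyl-6-vinyl-5,6-dihydro-2H-pyran-2-yl]acetate
Product: 11 2-[(2S,5R,6R)-5-(4-methoxyphenoxy)-3-methyl-6-vinyl-5,6-dihydro-2H-pyran-2-yl]acetic acid
Conditions: LiOH, THF/H2O, 0 °C to rt; then 1 M HCl
Reagents that add atoms: lithium hydroxide [Li+].[OH-]
Why: Saponification of the methyl ester; the aryl allyl ether and the ring ether should survive cold aqueous hydroxide.

**Step 9**
Reactants: 11 2-[(2S,5R,6R)-5-(4-methoxyphenoxy)-3-methyl-6-vinyl-5,6-dihydro-2H-pyran-2-yl]acetic acid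
Product: 13 3-diazo-1-[(2S,5R,6R)-5-(4-methoxyphenoxy)-3-methyl-6-vinyl-5,6-dihydro-2H-pyran-2-yl]butan-2-one, via mixed isobutyl carbonic anhydride 12 (not isolated)
Conditions: i-BuOCOCl, Et3N, THF, −20 °C; then CH3CHN2, Et2O, −20 to 0 °C
Reagents that add atoms: diazoethane CC=[N+]=[N-]
Why: Acylation of a diazoalkane by a mixed anhydride (first stage of the Arndt–Eistert sequence) gives the alpha-methyl diazo ketone without touching a stereocentre.

**Step 10**
Reactants: 13 3-diazo-1-[(2S,5R,6R)-5-(4-methoxyphenoxy)-3-methyl-6-vinyl-5,6-dihydro-2H-pyran-2-yl]butan-2-one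
Product: 15 (1S,2Z,4S,5E,8S)-4-(4-methoxyphenoxy)-2,8-dimethyl-11-oxabicyclo[6.2.1]undeca-2,5-dien-9-one, via bicyclic oxonium ylide 14 (not isolated)
Conditions: Rh2(NHCOCF3)4 (2 mol %), CH2Cl2, reflux, slow addition of 13
Reagents that add atoms: none
Why: The divalent rhodium carbenoid formed from 13 by loss of N2 is attacked by the ring oxygen, which closes the five-membered oxonium ring by the O–C10 bond (ylide 14); the ylide then undergoes a [2,3]-sigmatropic shift in which C10 bonds to the vinyl terminus C9 while O–C7 breaks, so the six-membered ring grows by three atoms into the ten-membered carbocycle. The closest known reaction type is the copper- or rhodium-catalysed oxonium ylide formation and [2,3] ring expansion of 2-alkenyl-tetrahydropyranyl diazo ketones to 11-oxabicyclo[6.2.1]undecenones. The oxolan-3-one ring closes by attack of an ether lone pair on the carbenoid carbon through a five-membered array (5-exo type), and the carbocycle arises through the five-centre envelope transition state of the [2,3] shift. The quaternary centre C10 is controlled by C3: the vinyl group lies on the same face of the oxonium ring as C4, so C9 is delivered cis to C4 and only the cis-bridged bicycle (10S from 3S) can form; the E geometry of C7=C8 is expected from the rhodium carboxamidate catalyst acting on the 2,6-cis pyran. The step needs ylide formation to outrun 1,2-hydride shift from the methyl group, C–H insertion and cyclopropanation, and needs the exocyclic vinyl group to migrate in place of the ring allyl unit C3–C4=C5 or a [1,2] shift; the five-membered contact between oxygen and carbenoid, the carboxamidate ligands, and the ring C3–O bond lying near the nodal plane of the C4=C5 pi system should secure this.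

**Step 11**
Reactants: 15 (1S,2Z,4S,5E,8S)-4-(4-methoxyphenoxy)-2,8-dimethyl-11-oxabicyclo[6.2.1]undeca-2,5-dien-9-one
Product: 17 (2Z,4S,5E,8S)-4-(4-methoxyphenoxy)-2,8-dimethyl-11-oxabicyclo[6.2.1]undeca-1(10),2,5-trien-9-one, via lithium enolate 16 (not isolated)
Conditions: LiN(i-Pr)2, THF, −78 °C; then PhS(Cl)=N-t-Bu, −78 °C
Reagents that add atoms: none
Why: Mukaiyama dehydrogenation: C2 is the only enolisable position, and syn elimination of the sulfur adduct toward the bridgehead C3–H gives the 3(2H)-furanone, deleting the auxiliary C3 centre as planned.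

**Step 12**
Reactants: 17 (2Z,4S,5E,8S)-4-(4-methoxyphenoxy)-2,8-dimethyl-11-oxabicyclo[6.2.1]undeca-1(10),2,5-trien-9-one
Product: 18 (2Z,4S,5E,8S)-4-hydroxy-2,8-dimethyl-11-oxabicyclo[6.2.1]undeca-1(10),2,5-trien-9-one
Conditions: (NH4)2Ce(NO3)6, MeCN/H2O (4:1), 0 °C
Reagents that add atoms: none
Why: Oxidative removal of the 4-methoxyphenyl ether cleaves the aryl–oxygen bond through the arene radical cation, so the allylic alcohol is freed with retention at C6.

**Step 13**
Reactants: 18 (2Z,4S,5E,8S)-4-hydroxy-2,8-dimethyl-11-oxabicyclo[6.2.1]undeca-1(10),2,5-trien-9-one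
Product: 19 (2Z,4R,5R,6R,8S)-5,6-epoxy-4-hydroxy-2,8-dimethyl-11-oxabicyclo[6.2.1]undeca-1(10),2-dien-9-one (epoxide erythro, anti, to the hydroxyl)
Conditions: Ti(OiPr)4 (20 mol %), D-(−)-diisopropyl tartrate, t-BuOOH, 4 Å MS, CH2Cl2, −20 °C
Reagents that add atoms: tert-butyl hydroperoxide CC(C)(C)OO
Why: Sharpless asymmetric epoxidation in its matched (fast kinetic-resolution) sense: for this carbinol configuration the D-tartrate catalyst should epoxidise the E-disubstituted C7=C8 alkene to the erythro epoxy alcohol (7R,8R in germacrane labels) and is mismatched for the other allylic alkene, which is also Z-trisubstituted and conjugated.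

**Step 14**
Reactants: 19 (2Z,4R,5R,6R,8S)-5,6-epoxy-4-hydroxy-2,8-dimethyl-11-oxabicyclo[6.2.1]undeca-1(10),2-dien-9-one; 20 2-(diethoxyphosphoryl)acetic acid
Product: 21 (2Z,4R,5S,6R,8S)-5,6-epoxy-2,8-dimethyl-9-oxo-11-oxabicyclo[6.2.1]undeca-1(10),2-dien-4-yl 2-(diethoxyphosphoryl)acetate
Conditions: EDC, DMAP (cat.), CH2Cl2, 0 °C to rt
Reagents that add atoms: none
Why: Steglich-type carbodiimide esterification of the secondary alcohol; no stereocentre is touched.

**Step 15**
Reactants: 21 (2Z,4R,5S,6R,8S)-5,6-epoxy-2,8-dimethyl-9-oxo-11-oxabicyclo[6.2.1]undeca-1(10),2-dien-4-yl 2-(diethoxyphosphoryl)acetate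
Product: 23 (6R,7R,8R,10S)-8-hydroxy-1-oxo-3,10-epoxygermacra-2,4Z,11(13)-trien-12,6-olide, via sodium salt of phosphono lactone 22 (not isolated)
Conditions: NaH (1.1 equiv), THF, 0 to 45 °C; then (CH2O)n, rt
Reagents that add atoms: formaldehyde C=O
Why: Proposed new method: the phosphonoacetate carbanion, held on the C6 oxygen, should open the anti-disposed epoxide at C7 in a 5-exo-tet SN2 reaction with inversion (setting 7R, leaving the 8R C–O bond untouched and giving the trans-fused lactone); the C8 alkoxide is then quenched by the more acidic phosphono lactone 22, whose anion undergoes Horner–Wadsworth–Emmons methylenation with formaldehyde; the closest known reaction types are the intermolecular opening of epoxides by phosphonoacetate anions to alpha-phosphono-gamma-lactones followed by formaldehyde olefination, and the C-2-selective intramolecular opening of 2,3-epoxy alcohol derivatives by O-tethered nucleophiles.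

**Step 16**
Reactants: 24 tert-butyl 2-(triphenylphosphoranylidene)propanoate; 25 glycolaldehyde dimer (1,4-dioxane-2,5-diol)
Product: 26 tert-butyl (E)-4-hydroxy-2-methylbut-2-enoate
Conditions: CH2Cl2, rt (25 at 0.5 equiv)
Reagents that add atoms: none
Why: Wittig olefination with a stabilised ylide gives the (E)-trisubstituted enoate; the dimer reacts as monomeric glycolaldehyde.

**Step 17**
Reactants: 26 tert-butyl (E)-4-hydroxy-2-methylbut-2-enoate
Product: 27 tert-butyl (E)-4-acetoxy-2-methylbut-2-enoate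
Conditions: Ac2O, pyridine, DMAP (cat.), CH2Cl2, 0 °C to rt
Reagents that add atoms: acetic anhydride CC(=O)OC(C)=O
Why: Acetylation of the primary allylic alcohol.

**Step 18**
Reactants: 27 tert-butyl (E)-4-acetoxy-2-methylbut-2-enoate
Product: 28 (E)-4-acetoxy-2-methylbut-2-enoic acid
Conditions: CF3CO2H, CH2Cl2, 0 °C to rt
Reagents that add atoms: none
Why: Acidolysis of the tert-butyl ester (E1 loss of isobutene) leaves the acetate and the E alkene intact.

**Step 19**
Reactants: 23 (6R,7R,8R,10S)-8-hydroxy-1-oxo-3,10-epoxygermacra-2,4Z,11(13)-trien-12,6-olide; 28 (E)-4-acetoxy-2-methylbut-2-enoic acid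
Product: 30 (6R,7R,8R,10S)-8-[(E)-4-acetoxy-2-methylbut-2-enoyloxy]-1-oxo-3,10-epoxygermacra-2,4Z,11(13)-trien-12,6-olide (CNP0387534.1), via mixed trichlorobenzoic anhydride 29 (not isolated)
Conditions: 2,4,6-Cl3C6H2COCl, Et3N, toluene, rt; then 23, DMAP, rt
Reagents that add atoms: none
Why: Yamaguchi esterification acylates the hindered secondary C8 hydroxyl with retention under conditions mild enough for the methylene lactone and the allylic acetate.

**Compound list**

1 | furan-3-ylmethanol | OCc1ccoc1 | starting material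
2 | trimethyl orthoacetate | CC(OC)(OC)OC | starting material
3 | methyl 2-(3-methylfuran-2-yl)acetate | COC(=O)Cc1occc1C | intermediate
4 | methyl 2-(5-formyl-3-methylfuran-2-yl)acetate | COC(=O)Cc1oc(C=O)cc1C | intermediate
5 | methyl 2-[5-(1-hydroxyprop-2-en-1-yl)-3-methylfuran-2-yl]acetate (racemic) | COC(=O)Cc1oc(C(O)C=C)cc1C | intermediate
6 | methyl 2-[(6R)-2-hydroxy-3-methyl-5-oxo-6-vinyl-5,6-dihydro-2H-pyran-2-yl]acetate | O1C(O)(CC(=O)OC)C(C)=CC(=O)[C@H]1C=C | intermediate
7 | methyl 2-[(2S,6R)-3-methyl-5-oxo-6-vinyl-5,6-dihydro-2H-pyran-2-yl]acetate | O1[C@@H](CC(=O)OC)C(C)=CC(=O)[C@H]1C=C | intermediate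
8 | methyl 2-[(2S,5S,6R)-5-hydroxy-3-methyl-6-vinyl-5,6-dihydro-2H-pyran-2-yl]acetate | O1[C@@H](CC(=O)OC)C(C)=C[C@H](O)[C@H]1C=C | intermediate
9 | 4-methoxyphenol | COc1ccc(O)cc1 | starting material
10 | methyl 2-[(2S,5R,6R)-5-(4-methoxyphenoxy)-3-methyl-6-vinyl-5,6-dihydro-2H-pyran-2-yl]acetate | O1[C@@H](CC(=O)OC)C(C)=C[C@@H](Oc2ccc(OC)cc2)[C@H]1C=C | intermediate
11 | 2-[(2S,5R,6R)-5-(4-methoxyphenoxy)-3-methyl-6-vinyl-5,6-dihydro-2H-pyran-2-yl]acetic acid | O1[C@@H](CC(=O)O)C(C)=C[C@@H](Oc2ccc(OC)cc2)[C@H]1C=C | intermediate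
12 | mixed isobutyl carbonic anhydride of 11 | O1[C@@H](CC(=O)OC(=O)OCC(C)C)C(C)=C[C@@H](Oc2ccc(OC)cc2)[C@H]1C=C | intermediate
13 | 3-diazo-1-[(2S,5R,6R)-5-(4-methoxyphenoxy)-3-methyl-6-vinyl-5,6-dihydro-2H-pyran-2-yl]butan-2-one | O1[C@@H](CC(=O)C(C)=[N+]=[N-])C(C)=C[C@@H](Oc2ccc(OC)cc2)[C@H]1C=C | intermediate
14 | bicyclic oxonium ylide (ring oxygen bonded to C3, C7 and C10; carbanion at C10) | C[C-]1C(=O)C[C@H]2C(C)=C[C@@H](Oc3ccc(OC)cc3)[C@@H](C=C)[O+]12 | intermediate
15 | (1S,2Z,4S,5E,8S)-4-(4-methoxyphenoxy)-2,8-dimethyl-11-oxabicyclo[6.2.1]undeca-2,5-dien-9-one | C[C@]12C/C=C/[C@H](Oc3ccc(OC)cc3)/C=C(/C)[C@H](CC1=O)O2 | intermediate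
16 | lithium enolate of 15 | C[C@]12C/C=C/[C@H](Oc3ccc(OC)cc3)/C=C(/C)[C@H](C=C1[O-])O2.[Li+] | intermediate
17 | (2Z,4S,5E,8S)-4-(4-methoxyphenoxy)-2,8-dimethyl-11-oxabicyclo[6.2.1]undeca-1(10),2,5-trien-9-one | C[C@]12C/C=C/[C@H](Oc3ccc(OC)cc3)/C=C(/C)C(=CC1=O)O2 | intermediate
18 | (2Z,4S,5E,8S)-4-hydroxy-2,8-dimethyl-11-oxabicyclo[6.2.1]undeca-1(10),2,5-trien-9-one | C[C@]12C/C=C/[C@H](O)/C=C(/C)C(=CC1=O)O2 | intermediate
19 | (2Z,4R,5R,6R,8S)-5,6-epoxy-4-hydroxy-2,8-dimethyl-11-oxabicyclo[6.2.1]undeca-1(10),2-dien-9-one | C[C@]12C[C@H]3O[C@@H]3[C@H](O)/C=C(/C)C(=CC1=O)O2 | intermediate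
20 | 2-(diethoxyphosphoryl)acetic acid | CCOP(=O)(CC(=O)O)OCC | starting material
21 | (2Z,4R,5S,6R,8S)-5,6-epoxy-2,8-dimethyl-9-oxo-11-oxabicyclo[6.2.1]undeca-1(10),2-dien-4-yl 2-(diethoxyphosphoryl)acetate | C[C@]12C[C@H]3O[C@@H]3[C@H](OC(=O)CP(=O)(OCC)OCC)/C=C(/C)C(=CC1=O)O2 | intermediate
22 | (6R,7R,8R,10S)-11-(diethoxyphosphoryl)-8-hydroxy-1-oxo-3,10-epoxygermacra-2,4Z-dien-12,6-olide (C11 epimers, formed as sodium salt) | CCOP(=O)(OCC)C1C(=O)O[C@@H]2/C=C(/C)C3=CC(=O)[C@](C)(C[C@@H](O)[C@@H]12)O3 | intermediate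
23 | (6R,7R,8R,10S)-8-hydroxy-1-oxo-3,10-epoxygermacra-2,4Z,11(13)-trien-12,6-olide | C=C1C(=O)O[C@@H]2/C=C(/C)C3=CC(=O)[C@](C)(C[C@@H](O)[C@@H]12)O3 | intermediate
24 | tert-butyl 2-(triphenylphosphoranylidene)propanoate | CC(C(=O)OC(C)(C)C)=P(c1ccccc1)(c1ccccc1)c1ccccc1 | starting material
25 | glycolaldehyde dimer (1,4-dioxane-2,5-diol) | OC1COC(O)CO1 | starting material
26 | tert-butyl (E)-4-hydroxy-2-methylbut-2-enoate | CC(C)(C)OC(=O)/C(C)=C/CO | intermediate
27 | tert-butyl (E)-4-acetoxy-2-methylbut-2-enoate | CC(C)(C)OC(=O)/C(C)=C/COC(C)=O | intermediate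
28 | (E)-4-acetoxy-2-methylbut-2-enoic acid | OC(=O)/C(C)=C/COC(C)=O | intermediate
29 | mixed anhydride of 28 and 2,4,6-trichlorobenzoic acid | O=C(OC(=O)/C(C)=C/COC(C)=O)c1c(Cl)cc(Cl)cc1Cl | intermediate
30 | (6R,7R,8R,10S)-8-[(E)-4-acetoxy-2-methylbut-2-enoyloxy]-1-oxo-3,10-epoxygermacra-2,4Z,11(13)-trien-12,6-olide (CNP0387534.1) | C=C1C(=O)O[C@@H]2/C=C(/C)C3=CC(=O)[C@](C)(C[C@@H](OC(=O)/C(C)=C/COC(C)=O)[C@@H]12)O3 | target

**Step count and risks**

Total step count: 19. Longest linear sequence: 16 (steps 1–15 and 19); steps 16–18 make the side-chain acid.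

Steps most likely to fail:

1. Step 15 (proposed new method). The stabilised carbanion may be too weak a nucleophile for the epoxide, may add reversibly to C5 of the dienone, or the freed C8 alkoxide may trans-lactonise. The fallback uses known chemistry, sets out from 19 and returns at 30. Compound 19 would be O-propargylated (propargyl bromide, Ag2O) to the propargyl ether F1. A Nugent–RajanBabu cyclisation (Cp2TiCl2, Zn, THF; trivalent titanium) would open the epoxide homolytically at C7 and close 5-exo-dig onto the alkyne, giving the 3-methylene-tetrahydrofuran alcohol F2 with the C8–O bond retained. Yamaguchi acylation with 28 would give the ester F3. Allylic oxidation of the ring CH2 between oxygen and the exocyclic alkene (CrO3·2C5H5N, CH2Cl2) would then give 30.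

2. Step 10. The methyl-substituted carbenoid may undergo 1,2-hydride migration to an enone faster than it is captured by the ring oxygen. The fallback sets out from 11 and returns at 17. The mixed anhydride 12 would be treated with diazomethane to give the terminal diazo ketone F4. Ring expansion under the same catalyst, Rh2(NHCOCF3)4, which is the most closely precedented case, would give the bicyclic ketone lacking the methyl group F5. Mukaiyama dehydrogenation as in step 11 would give the 2-unsubstituted furanone F6. Deprotonation at C10 (LiN(SiMe3)2, THF, −78 °C) and C-methylation with MeI would give 17; the bridgehead carbon has only one open position, so the configuration at C10 is fixed by the bridge.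

3. Step 13. Site and facial selectivity of the titanium tartrate epoxidation may be poor on a doubly allylic carbinol held in the bridged ring. The fallback sets out from 18 and returns at 19. Oxidation with MnO2 would give the cross-conjugated dienone F7. Weitz–Scheffer epoxidation (t-BuOOH, DBU) of the more electrophilic E-disubstituted enone would give the epoxy ketone F8, with the face set by the bridged bicycle. Chelation-controlled reduction with Zn(BH4)2 would give the erythro epoxy alcohol 19.

**Further compounds**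

F1 | step 15 | (2Z,4R,5S,6R,8S)-5,6-epoxy-2,8-dimethyl-4-(prop-2-yn-1-yloxy)-11-oxabicyclo[6.2.1]undeca-1(10),2-dien-9-one | C[C@]12C[C@H]3O[C@@H]3[C@H](OCC#C)/C=C(/C)C(=CC1=O)O2
F2 | step 15 | (6R,7R,8R,10S)-8-hydroxy-1-oxo-3,10:6,12-diepoxygermacra-2,4Z,11(13)-triene (methylene tetrahydrofuran in place of the lactone) | C=C1CO[C@@H]2/C=C(/C)C3=CC(=O)[C@](C)(C[C@@H](O)[C@@H]12)O3
F3 | step 15 | 8-O-[(E)-4-acetoxy-2-methylbut-2-enoyl] derivative of F2 | C=C1CO[C@@H]2/C=C(/C)C3=CC(=O)[C@](C)(C[C@@H](OC(=O)/C(C)=C/COC(C)=O)[C@@H]12)O3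
F4 | step 10 | 1-diazo-3-[(2S,5R,6R)-5-(4-methoxyphenoxy)-3-methyl-6-vinyl-5,6-dihydro-2H-pyran-2-yl]propan-2-one | O1[C@@H](CC(=O)C=[N+]=[N-])C(C)=C[C@@H](Oc2ccc(OC)cc2)[C@H]1C=C
F5 | step 10 | 4-(4-methoxyphenoxy)-2-methyl-11-oxabicyclo[6.2.1]undeca-2Z,5E-dien-9-one (15 without the C8 methyl group) | O=C1C[C@@H]2O[C@H]1C/C=C/[C@H](Oc3ccc(OC)cc3)/C=C2/C
F6 | step 10 | 4-(4-methoxyphenoxy)-2-methyl-11-oxabicyclo[6.2.1]undeca-1(10),2Z,5E-trien-9-one (17 without the C8 methyl group) | O=C1C=C2O[C@H]1C/C=C/[C@H](Oc3ccc(OC)cc3)/C=C2/C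
F7 | step 13 | (2Z,5E,8S)-2,8-dimethyl-11-oxabicyclo[6.2.1]undeca-1(10),2,5-triene-4,9-dione | C[C@]12C/C=C/C(=O)/C=C(/C)C(=CC1=O)O2
F8 | step 13 | (2Z,5S,6R,8S)-5,6-epoxy-2,8-dimethyl-11-oxabicyclo[6.2.1]undeca-1(10),2-diene-4,9-dione | C[C@]12C[C@H]3O[C@@H]3C(=O)/C=C(/C)C(=CC1=O)O2
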